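Retrosynthesis: the 3α,4β-diol goes back to a C3,C4-alkene (epoxide, then water at C4) and the axial C6 benzoate to a C6 ketone. The ring-fusion bond C5–C10 is then cut to an (E,E)-cyclodeca-1(10),4-dienyl ester, and the ten-membered ring is cut at C6–C7 to 12-bromofarnesal.
Enabling feature (eudesmane numbering; ring A = C1–C5 and C10, ring B = C5–C10): C5–C10 is the bond shared by rings A and B. Without it the frame is a ten-membered ring whose E-alkenes C1=C10 and C4=C5 face each other, so a cation at the methyl-bearing C10 is within reach of C5.
Forward: the farnesol chain is functionalised at both ends and closed to the ten-membered ring by a CrCl2-mediated allylation (C6–C7). Rings A and B then arise together in the acid-induced transannular cyclisation; C6 inversion, benzoylation, epoxidation and hydrolysis complete the oxygen pattern.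
Stereochemistry: C6/C7 trans from the chair transition state of the allylchromium addition; absolute configuration from separation of the diastereomeric (S)-O-methylmandelates; C5 and C10 from the chair–chair conformer of the cyclodecadiene. C6β comes from hydride attack anti to the C10 methyl, C3 and C4 from α-epoxidation and axial water attack at C4.
The cyclisation is run on the 6α-ester (trans to the isopropyl group). This is the isomer the ring closure delivers, and only it can hold both the C6 and C7 substituents pseudo-equatorial in the reactive conformer; a 6β-ester would be pressed against the C4 methyl (allylic 1,3-strain). The 6β-oxygen of the target is therefore set afterwards on the rigid decalin.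

Key step: step 9

Remark: the germacrane intermediates carry the same atom numbers as the eudesmanes, β means the face of the C10 methyl, and the SMILES of racemic intermediates show the enantiomer that is carried on after the resolution.

Step 1
Reactants: 1 (2E,6E)-farnesol
Product: 2 tert-butyl(dimethyl)silyl ether of (2E,6E)-farnesol
Conditions: TBSCl, imidazole, DMF, 0 °C to rt
Reagents that add atoms: tert-butyldimethylsilyl chloride, CC(C)(C)[Si](C)(C)Cl
Why: Imidazole-promoted silylation masks the C1 hydroxyl, so that later only the new C12 hydroxyl is turned into the bromide; no stereocentre is involved.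

Step 2
Reactants: 2 tert-butyl(dimethyl)silyl ether of (2E,6E)-farnesol
Product: 3 (2E,6E,10E)-12-[tert-butyl(dimethyl)silyloxy]-2,6,10-trimethyldodeca-2,6,10-trien-1-ol
Conditions: SeO2 (cat.), t-BuOOH, salicylic acid (cat.), CH2Cl2, 0 °C to rt
Reagents that add atoms: selenium dioxide, O=[Se]=O (catalytic oxygen carrier); tert-butyl hydroperoxide, CC(C)(C)OO (terminal oxygen source)
Why: Riley-type allylic oxidation (ene reaction, then [2,3]-sigmatropic shift) should hydroxylate the (E)-methyl of the terminal, most electron-rich alkene, the inner alkenes being less reactive and the C2,C3-alkene deactivated by the allylic silyloxy group.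

Step 3
Reactants: 3 (2E,6E,10E)-12-[tert-butyl(dimethyl)silyloxy]-2,6,10-trimethyldodeca-2,6,10-trien-1-ol
Product: 4 tert-butyl(dimethyl)silyl ether of (2E,6E,10E)-12-bromofarnesol
Conditions: CBr4, PPh3, CH2Cl2, 0 °C
Reagents that add atoms: carbon tetrabromide, BrC(Br)(Br)Br
Why: The Appel reaction replaces the primary allylic hydroxyl by bromide through SN2 displacement of the alkoxyphosphonium ion, without allylic transposition and without loss of the silyl ether.

Step 4
Reactants: 4 tert-butyl(dimethyl)silyl ether of (2E,6E,10E)-12-bromofarnesol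
Product: 5 (2E,6E,10E)-12-bromo-3,7,11-trimethyldodeca-2,6,10-trien-1-ol
Conditions: aq. HF, MeCN, 0 °C
Reagents that add atoms: none
Why: Acidic fluoride cleaves the primary silyl ether (desilylation driven by the Si–F bond) in a medium that offers no nucleophile able to displace the allylic bromide.

Step 5
Reactants: 5 (2E,6E,10E)-12-bromo-3,7,11-trimethyldodeca-2,6,10-trien-1-ol
Product: 6 (2E,6E,10E)-12-bromo-3,7,11-trimethyldodeca-2,6,10-trienal
Conditions: MnO2, CH2Cl2, rt
Reagents that add atoms: none
Why: Activated MnO2 oxidises allylic alcohols to enals under neutral conditions with retention of the 2E geometry and leaves the allylic bromide alone.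

Step 6
Reactants: 6 (2E,6E,10E)-12-bromo-3,7,11-trimethyldodeca-2,6,10-trienal
Product: 8 rac-(1(10)E,4E,6R,7S)-germacra-1(10),4,11-trien-6-ol (6,7-trans), via allylchromium dichloride 7 (not isolated)
Conditions: CrCl2 (excess), THF, slow addition at high dilution, rt; aq. NH4Cl
Reagents that add atoms: none
Why: In this intramolecular Nozaki–Hiyama allylation divalent chromium inserts into the C–Br bond and the allylchromium adds through its γ-carbon (C7) to the aldehyde via a chair Zimmerman–Traxler transition state, which sets C6 and C7 anti (6α-hydroxyl, 7β-isopropenyl, racemic) while both ring alkenes keep their E geometry.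

Step 7
Reactants: 8 rac-(1(10)E,4E,6R,7S)-germacra-1(10),4,11-trien-6-ol
Product: 9 rac-(1(10)E,4E,6S,7S)-germacra-1(10),4-dien-6-ol
Conditions: H2 (1 atm), RhCl(PPh3)3 (cat.), benzene, rt
Reagents that add atoms: none
Why: Homogeneous hydrogenation with RhCl(PPh3)3 discriminates by substitution and should reduce only the 1,1-disubstituted isopropenyl alkene; no stereocentre changes (the C6 descriptor changes only because the priorities change).

Step 8
Reactants: 9 rac-(1(10)E,4E,6S,7S)-germacra-1(10),4-dien-6-ol; 10 (2S)-2-methoxy-2-phenylacetic acid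
Product: 11 (1(10)E,4E,6S,7S)-germacra-1(10),4-dien-6-yl (2S)-2-methoxy-2-phenylacetate
Conditions: DCC, DMAP (cat.), CH2Cl2, 0 °C to rt; chromatographic separation of the two diastereomeric esters on Et3N-buffered silica
Reagents that add atoms: (2S)-2-methoxy-2-phenylacetic acid 10, CO[C@H](C(=O)O)c1ccccc1
Why: Steglich esterification with the enantiopure acid converts the two enantiomers into separable diastereomers, the (6S,7S) ester being recognised by the phenyl shielding pattern of O-methylmandelates, and the ester left in place is the acyloxy group wanted for the next step.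

Step 9
Reactants: 11 (1(10)E,4E,6S,7S)-germacra-1(10),4-dien-6-yl (2S)-2-methoxy-2-phenylacetate
Product: 12 (5αH,7αH)-eudesm-3-en-6α-yl (2S)-2-methoxy-2-phenylacetate
Conditions: TsOH·H2O (cat.), CH2Cl2, 0 °C to rt
Reagents that add atoms: none
Why: The acid protonates C1 of the C1,C10-alkene (the C4,C5-alkene is less basic because of the allylic acyloxy group at C6), the tertiary C10 cation is attacked across the ring by C5, and the resulting C4 cation loses a proton from C3. The closest known reaction is the acid-induced transannular cation–olefin cyclisation of (E,E)-germacra-1(10),4-dienes, 6-acyloxy members such as the germacranolides included, to trans-fused eudesmanes. With respect to the attacking C4,C5-alkene the new C5–C10 bond closes ring A in the 6-endo mode and ring B in the 6-exo mode. C5 and C10 are set by the chair–chair conformer of the ten-membered ring in which the C7 isopropyl and the C6 acyloxy group are both pseudo-equatorial and the two alkenes lie parallel with their methyl groups syn, so that anti addition across each alkene gives the 10β-methyl and the 5α-hydrogen relative to C7. The step needs proton loss toward C3 rather than C15 or C5: a C4,C5-alkene would suffer allylic 1,3-strain between C15 and the 6α-ester, and the exocyclic isomer can return to the C4 cation under the same acid and settle as the trisubstituted ring alkene. The equatorial ester cannot reach the empty orbital at C4, so capture of the cation by the acyl oxygen is not expected.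

Step 10
Reactants: 12 (5αH,7αH)-eudesm-3-en-6α-yl (2S)-2-methoxy-2-phenylacetate
Product: 13 (5αH,7αH)-eudesm-3-en-6α-ol
Conditions: LiAlH4, Et2O, 0 °C
Reagents that add atoms: none
Why: Hydride reduction cleaves the hindered equatorial ester at the acyl carbon and releases the 6α-alcohol without touching the trisubstituted alkene or any stereocentre.

Step 11
Reactants: 13 (5αH,7αH)-eudesm-3-en-6α-ol
Product: 14 (5αH,7αH)-eudesm-3-en-6-one
Conditions: Dess–Martin periodinane, NaHCO3, CH2Cl2, 0 °C to rt
Reagents that add atoms: none
Why: Dess–Martin oxidation under bicarbonate buffer forms the ketone at neutral pH, which should keep the C3,C4-alkene out of conjugation and leave C5 and C7 unepimerised.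

Step 12
Reactants: 14 (5αH,7αH)-eudesm-3-en-6-one
Product: 15 (5αH,7αH)-eudesm-3-en-6β-ol
Conditions: LiAlH4, Et2O, −78 °C
Reagents that add atoms: none
Why: Hydride addition to the trans-decalone should come from the α-face because the axial path on the β-face is blocked by the syn-axial C10 methyl, so the hydroxyl ends up axial (6β), as in the hydride reduction of 6-oxo-5α-steroids.

Step 13
Reactants: 15 (5αH,7αH)-eudesm-3-en-6β-ol; 16 benzoyl chloride
Product: 17 (5αH,7αH)-eudesm-3-en-6β-yl benzoate
Conditions: DMAP (cat.), pyridine, 60 °C
Reagents that add atoms: benzoyl chloride 16, O=C(Cl)c1ccccc1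
Why: DMAP-catalysed acylation through the N-benzoylpyridinium ion is forceful enough for the hindered axial alcohol, and C6 keeps its configuration because its C–O bond is not broken.

Step 14
Reactants: 17 (5αH,7αH)-eudesm-3-en-6β-yl benzoate
Product: 18 (5αH,7αH)-3α,4α-epoxyeudesman-6β-yl benzoate
Conditions: mCPBA, NaHCO3, CH2Cl2, 0 °C
Reagents that add atoms: 3-chloroperoxybenzoic acid, O=C(OO)c1cccc(Cl)c1
Why: Peracid epoxidation (Prilezhaev reaction) should occur on the α-face of the C3,C4-alkene, since the β-face is screened by the axial C10 methyl and the axial C6 benzoate, which sets the C3–O bond α.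

Step 15
Reactants: 18 (5αH,7αH)-3α,4α-epoxyeudesman-6β-yl benzoate
Product: 19 (5αH,7αH)-3α,4β-dihydroxyeudesman-6β-yl benzoate (target)
Conditions: HClO4 (cat.), THF–H2O, 0 °C to rt
Reagents that add atoms: water, O
Why: Acid-catalysed epoxide hydrolysis follows the Fürst–Plattner rule, water attacking the tertiary C4 from the β-face with inversion to give the trans-diaxial 3α,4β-diol, and any participation by the axial benzoate carbonyl would deliver oxygen to the same face of C4.

Compound list
1 | (2E,6E)-farnesol | CC(C)=CCC/C(C)=C/CC/C(C)=C/CO | starting material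
2 | tert-butyl(dimethyl)silyl ether of (2E,6E)-farnesol | CC(C)=CCC/C(C)=C/CC/C(C)=C/CO[Si](C)(C)C(C)(C)C | intermediate
3 | (2E,6E,10E)-12-[tert-butyl(dimethyl)silyloxy]-2,6,10-trimethyldodeca-2,6,10-trien-1-ol | OC/C(C)=C/CC/C(C)=C/CC/C(C)=C/CO[Si](C)(C)C(C)(C)C | intermediate
4 | tert-butyl(dimethyl)silyl ether of (2E,6E,10E)-12-bromofarnesol | BrC/C(C)=C/CC/C(C)=C/CC/C(C)=C/CO[Si](C)(C)C(C)(C)C | intermediate
5 | (2E,6E,10E)-12-bromo-3,7,11-trimethyldodeca-2,6,10-trien-1-ol | BrC/C(C)=C/CC/C(C)=C/CC/C(C)=C/CO | intermediate
6 | (2E,6E,10E)-12-bromo-3,7,11-trimethyldodeca-2,6,10-trienal | BrC/C(C)=C/CC/C(C)=C/CC/C(C)=C/C=O | intermediate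
7 | [(2E,6E,10E)-2,6,10-trimethyl-12-oxododeca-2,6,10-trien-1-yl]chromium dichloride (formed in the flask, not isolated) | Cl[Cr](Cl)C/C(C)=C/CC/C(C)=C/CC/C(C)=C/C=O | intermediate
8 | rac-(1(10)E,4E,6R,7S)-germacra-1(10),4,11-trien-6-ol (6α-hydroxyl, 7β-isopropenyl) | C=C(C)[C@@H]1CC/C(C)=C/CC/C(C)=C/[C@H]1O | intermediate
9 | rac-(1(10)E,4E,6S,7S)-germacra-1(10),4-dien-6-ol (6α-hydroxyl, 7β-isopropyl) | CC(C)[C@@H]1CC/C(C)=C/CC/C(C)=C/[C@H]1O | intermediate
10 | (2S)-2-methoxy-2-phenylacetic acid [(S)-O-methylmandelic acid] | CO[C@H](C(=O)O)c1ccccc1 | starting material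
11 | (1(10)E,4E,6S,7S)-germacra-1(10),4-dien-6-yl (2S)-2-methoxy-2-phenylacetate | CC(C)[C@@H]1CC/C(C)=C/CC/C(C)=C/[C@H]1OC(=O)[C@@H](OC)c1ccccc1 | intermediate
12 | (5αH,7αH)-eudesm-3-en-6α-yl (2S)-2-methoxy-2-phenylacetate (10β-methyl, 7β-isopropyl) | CC(C)[C@@H]1CC[C@@]2(C)CCC=C(C)[C@@H]2[C@H]1OC(=O)[C@@H](OC)c1ccccc1 | intermediate
13 | (5αH,7αH)-eudesm-3-en-6α-ol | CC(C)[C@@H]1CC[C@@]2(C)CCC=C(C)[C@@H]2[C@H]1O | intermediate
14 | (5αH,7αH)-eudesm-3-en-6-one | CC(C)[C@@H]1CC[C@@]2(C)CCC=C(C)[C@@H]2C1=O | intermediate
15 | (5αH,7αH)-eudesm-3-en-6β-ol | CC(C)[C@@H]1CC[C@@]2(C)CCC=C(C)[C@@H]2[C@@H]1O | intermediate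
16 | benzoyl chloride | O=C(Cl)c1ccccc1 | starting material
17 | (5αH,7αH)-eudesm-3-en-6β-yl benzoate | CC(C)[C@@H]1CC[C@@]2(C)CCC=C(C)[C@@H]2[C@@H]1OC(=O)c1ccccc1 | intermediate
18 | (5αH,7αH)-3α,4α-epoxyeudesman-6β-yl benzoate | CC(C)[C@@H]1CC[C@@]2(C)CC[C@H]3O[C@@]3(C)[C@@H]2[C@@H]1OC(=O)c1ccccc1 | intermediate
19 | (5αH,7αH)-3α,4β-dihydroxyeudesman-6β-yl benzoate (4α-methyl, 10β-methyl, 7β-isopropyl) | CC(C)[C@@H]1CC[C@@]2(C)CC[C@@H](O)[C@](C)(O)[C@@H]2[C@@H]1OC(=O)c1ccccc1 | target

Total steps: 15. Longest linear sequence: 15 steps (1 to 19); compounds 10 and 16 are purchased.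

Steps most likely to fail

Step 9 (transannular cyclisation). What may go wrong: the C4 cation loses its proton from C15, or after re-protonation from C5, faster than from C3, so the alkene ends up outside ring A or at the ring fusion. The fallback separates ring formation from alkene placement. Setting out from 11, the cyclisation is run cold (BF3·OEt2, CH2Cl2, −78 °C), where the first-formed mixture is expected to be rich in the exocyclic alkene. That isomer, eudesm-4(15)-en-6α-yl (2S)-2-methoxy-2-phenylacetate F1, is accepted. F1 is then treated with RhCl3·3H2O in ethanol at 70 °C; rhodium hydride addition–elimination should move the exocyclic methylene into the ring as the trisubstituted alkene and stop there, because the C4,C5-position is strained by the 6α-ester. This comes back to the route at 12.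

Step 11 (oxidation to the β,γ-unsaturated ketone). What may go wrong: enolisation toward C5 during oxidation, isolation or the following reduction, which would move the C3,C4-alkene into conjugation with the ketone and erase the C5 configuration. The fallback turns the alkene into the epoxide before C6 is oxidised. Setting out from 13, mCPBA (NaHCO3, CH2Cl2, 0 °C) should attack the α-face to give 3α,4α-epoxyeudesman-6α-ol F2. Dess–Martin oxidation then gives 3α,4α-epoxyeudesman-6-one F3. LiAlH4 at −78 °C, where the ketone reacts far faster than the trisubstituted epoxide, should give 3α,4α-epoxyeudesman-6β-ol F4. Benzoylation of F4 with 16 (DMAP, pyridine, 60 °C) rejoins the route at 18.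

Step 6 (ten-membered ring closure). What may go wrong: intermolecular allylation to oligomers outruns closure of the strained ring, or the anti selectivity erodes. The fallback makes the carbocycle by ring contraction instead of direct closure. Setting out from 5, an intramolecular Williamson etherification (NaH, THF, high dilution) should close the far less strained thirteen-membered diallylic ether (3E,7E,11E)-3,7,11-trimethyl-1-oxacyclotrideca-3,7,11-triene F5. n-BuLi in THF at −78 °C should remove a proton from the O–CH2 group next to the alkene CH, giving the α-lithio ether 13-lithio-(3E,7E,11E)-3,7,11-trimethyl-1-oxacyclotrideca-3,7,11-triene F6 (not isolated). Its [2,3]-Wittig rearrangement joins that carbon (C6) to C7, opens the C–O bond and releases the isopropenyl group. The 6,7-trans alcohol is expected from the E-alkene through the envelope transition state, and the sequence comes back to the route at 8.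

Further compounds
F1 | step 9 | (5αH,7αH)-eudesm-4(15)-en-6α-yl (2S)-2-methoxy-2-phenylacetate | CC(C)[C@@H]1CC[C@@]2(C)CCCC(=C)[C@@H]2[C@H]1OC(=O)[C@@H](OC)c1ccccc1
F2 | step 11 | (5αH,7αH)-3α,4α-epoxyeudesman-6α-ol | CC(C)[C@@H]1CC[C@@]2(C)CC[C@H]3O[C@@]3(C)[C@@H]2[C@H]1O
F3 | step 11 | (5αH,7αH)-3α,4α-epoxyeudesman-6-one | CC(C)[C@@H]1CC[C@@]2(C)CC[C@H]3O[C@@]3(C)[C@@H]2C1=O
F4 | step 11 | (5αH,7αH)-3α,4α-epoxyeudesman-6β-ol | CC(C)[C@@H]1CC[C@@]2(C)CC[C@H]3O[C@@]3(C)[C@@H]2[C@@H]1O
F5 | step 6 | (3E,7E,11E)-3,7,11-trimethyl-1-oxacyclotrideca-3,7,11-triene | C1/C(C)=C/CC/C(C)=C/CC/C(C)=C/CO1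
F6 | step 6 | 13-lithio-(3E,7E,11E)-3,7,11-trimethyl-1-oxacyclotrideca-3,7,11-triene | [Li]C1OC/C(C)=C/CC/C(C)=C/CC/C(C)=C/1
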